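## Structural features

The target is a monocyclic, fully substituted 4H-pyran-4-one (ring atoms O1, C2–C6). It carries a methoxy group at C2, ethyl groups at C3 and C5, the carbonyl at C4 and an unbranched eleven-carbon chain (C1'–C11') at C6. Nine methylenes (C1'–C9') separate the ring from C10', which bears the acetoxy group and the terminal methyl C11'. C10' is the only stereocentre and is S (O > C9' > C11' > H). It has no stereogenic neighbour and lies ten bonds from the ring, so nothing in the molecule can direct it and it must be bought or set by a reagent. The fragile groups are the secondary acetate (lost to hydroxide, alkoxide and organometallic reagents) and the 2-methoxy-4-pyranone. The latter is a vinylogous carbonate that takes up nucleophiles at C2 and C6, is demethylated by strong acid and has acidic hydrogens at C1'. The real difficulties are placing the methyl group on the correct ring oxygen (2-methoxy-4-pyranone, not 4-methoxy-2-pyranone) and attaching a long, featureless chain with a remote stereocentre without a protecting-group detour for the acetate. The key step exploits the (CH2)9 tether: the C3'–C4' bond lies two methylenes from C6 and five from C10', so both halves behave as plain terminal alkenes in ruthenium-catalysed cross-metathesis.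

## Logic of the disconnections

**16 ⇒ 15.** No skeletal bond is cut; a double bond is written into the C3'–C4' bond of 16. An alkene in the tether is the retron for olefin metathesis and can be removed at the end. The gain is access to a convergent cut in the middle of the molecule. The forward step must saturate a 1,2-disubstituted alkene of either geometry while the two tetrasubstituted ring double bonds, the C4 carbonyl and the acetate stay untouched.

**15 ⇒ 9 + 14.** The C3'=C4' double bond is cut. This leaves all ring chemistry in 9 and the stereocentre with its acetate in 14, and makes both partners unhindered monosubstituted alkenes. A C23 compound falls into C14 and C11 halves of similar size, and no protecting group is needed because the acetate is already in place. The forward step must favour cross- over self-coupling and must not move the double bonds along the chain.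

**14 ⇒ 10 + 11 (through 12 and 13).** The acetyl C–O bond and the C3–C4 bond of 14 (C8'–C9' of the target) are cut. Cutting next to the carbinol-bearing CH2 reveals a three-carbon epoxide whose stereocentre is commercial. The stereocentre is bought, not made, and the rest is a six-carbon halide. The forward step must open 11 only at its unsubstituted carbon, so that the C–O stereocentre never reacts, and must acylate 13 in the same flask.

**9 ⇒ 7 (through 8).** The O–CH3 bond at C2 is cut. This converts a vinylogous carbonate, hard to assemble directly, into a 4-hydroxy-2-pyranone, the classical cyclisation product of a 3,5-diketo ester. The forward step must methylate the lactone carbonyl oxygen and not the C4 hydroxyl, which calls for a hard methylating agent on the neutral substrate.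

**7 ⇒ 6.** The lactone bond O1–C2 is cut. The ring becomes an open chain with a 1,3,5-oxygen pattern. The forward step needs the enol oxygen of the distal ketone to reach the ester; the two sp3 stereocentres of 6 are irrelevant because both become sp2.

**6 ⇒ 2 + 4 (through 5).** The C4–C5 bond of 6 (ring C5–C6) is cut. This brings the butenyl handle in with the acyl donor, so the finished ring never needs lateral deprotonation and allylation at a C6 methyl group, and the longest linear sequence is one step shorter. The forward step needs acylation at the γ-carbon of 5 only, stopping at the ketone.

**4 ⇒ 3.** The amide C–N bond is cut, leading to a commercial acid chloride. The forward step is a routine N-acylation.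

**2 ⇒ 1 + 1.** The C2–C3 bond of 2 (ring C3–C4) is cut. Ring carbons C2–C5 and both ethyl groups are a head-to-tail dimer of one four-carbon ester. The forward self-condensation is driven to completion by deprotonation of the product.

## Other disconnections considered

**Alternative 1:** The cut is inside the ring, at O1–C6 together with C5–I. It leads back to the acyclic ynone ester A1, methyl (15S)-15-(tert-butyldimethylsilyloxy)-2-ethyl-3-oxohexadec-4-ynoate. In the forward step N-iodosuccinimide would turn the C4≡C5 triple bond of A1 into an iodonium ion. The ester carbonyl oxygen would attack the chain-bearing alkyne carbon in a 6-endo-dig closure, and loss of the proton between the carbonyls would give the iodopyranone A2, 3-ethyl-5-iodo-2-methoxy-6-[(10S)-10-(tert-butyldimethylsilyloxy)undecyl]-4H-pyran-4-one.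
- In its favour: the ring methoxy is the ester methoxy, so the question of which oxygen is methylated never arises. On this point the alternative is better than the chosen plan. The closure needs no base, and ynone polarisation directs oxygen to the β-carbon.
- Against it here: C5 of the target carries ethyl, so the iodine must be exchanged in an extra sp2–sp3 coupling (for example EtZnCl with PdCl2(dppf)) at a position flanked on both sides. The doubly activated C–H of A1 may be iodinated in place of the alkyne, and 5-exo-dig closure to a furanone is a competing path. A1 must be made by acetylide chemistry that an acetate would not survive, so a silyl ether is put on and later removed before acetylation.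
- Comparison: structurally the alternative builds the ring around a finished chain, whereas the chosen plan takes ring carbons C2–C5 and both ethyl groups from one cheap ester and joins the chain later under neutral conditions. Mechanistically an electrophilic cyclisation with endo/exo and C/O selectivity questions stands against a metathesis with no regiochemical question but only statistical partner selection. In step count the alternative needs coupling, desilylation and acetylation after its key step, against one hydrogenation after step 7. On stereochemistry the two are equal, since both take C10' from the chiral pool.

**Alternative 2:** The cut is the C6–C1' bond between ring and chain. In the forward step the Grignard reagent A4, [(10S)-10-(tert-butyldimethylsilyloxy)undecyl]magnesium bromide, would add with catalytic CuI in a 1,4-sense to one of the two equivalent methoxy-bearing carbons of the symmetric pyranone A3, 3,5-diethyl-2,6-dimethoxy-4H-pyran-4-one. Loss of methoxide would give A5, 6-[(10S)-10-(tert-butyldimethylsilyloxy)undecyl]-3,5-diethyl-2-methoxy-4H-pyran-4-one.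
- In its favour: it is the most convergent cut available, and the symmetry of A3 removes the O-methylation problem. On convergence and on ring regiochemistry the alternative is better than the chosen plan.
- Against it here: A5 still holds a second methoxy leaving group, so stopping at mono-substitution rests only on the lower electrophilicity of the product, and 1,2-addition at C4 is a further path. The partner likely to be needed in excess is the one carrying the stereocentre. An organomagnesium reagent excludes the acetate, so silylation, desilylation and acetylation are added. A4 needs a ten-carbon chain differentiated at both ends, which is longer to make than 14.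
- Comparison: structurally both plans join a ring piece to a chain piece, the alternative at the ring and the chosen plan three bonds away. Mechanistically a polar addition–elimination with a strongly basic nucleophile stands against a neutral carbene process that tolerates acetate and pyranone alike. In step economy the shorter ring synthesis is offset by the longer chain synthesis and the protecting-group steps, so the totals should be similar, and the chosen plan alone uses no protecting group. On stereochemical security the two are equal.

**Alternative 3:** No skeletal bond is cut; the C10'–H bond is disconnected, leading to the methyl ketone A6, 3,5-diethyl-2-methoxy-6-(10-oxoundecyl)-4H-pyran-4-one. In the forward step an (S)-selective ketoreductase, with NADPH recycled by isopropanol, would deliver hydride to the re face of the C10' carbonyl. This would give the alcohol A7, 3,5-diethyl-6-[(10S)-10-hydroxyundecyl]-2-methoxy-4H-pyran-4-one, which is then acetylated.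
- In its favour: a methyl ketone with a long unbranched second substituent is the model substrate for Prelog-type reductases, and the ring carbonyl is a vinylogous ester and not a substrate. The stereocentre is set catalytically from achiral material, and either enantiomer is available by choice of enzyme, so on flexibility the alternative is better. It is compatible with the same C3'–C4' assembly and is therefore a variant of the metathesis plan, not a rival.
- Against it here: A6 is lipophilic and poorly soluble in buffer, so a cosolvent or two-phase system and an enzyme screen would be needed. Enantiomeric purity would have to be proven on a late, oily intermediate, whereas the chosen plan buys it in a distillable epoxide. Reduction and acetylation add two steps after the chain is complete.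
- Comparison: structurally the skeleton is assembled the same way and only the origin of C10' differs (reagent control against chiral pool). Mechanistically facial selection by the enzyme depends on the active site telling methyl from the long chain, while the epoxide opening depends only on attack at a primary carbon; both are reliable and judged equal. In step economy the chosen plan is shorter by two steps.

Key step: step 7

Assumption: 15 is expected as an E/Z mixture and is named and drawn as the E isomer, since both isomers converge in step 8; opening 11 at its CH2 carbon leaves the CIP ranking at the stereocentre unchanged, so S in 11 is S in 14 and 16.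

## Route

Step 1
Reactants: 1 methyl butanoate (2 equiv)
Product: 2 methyl 2-ethyl-3-oxohexanoate
Conditions: NaH (0.6 equiv), MeOH (cat.), THF, reflux; then 1 M HCl, 0 °C
Reagents that add atoms: none
Why: Claisen self-condensation, pulled to completion because NaH irreversibly deprotonates the remaining α-hydrogen of the β-keto ester; the C2 stereocentre forms racemic and is later lost as a ring sp2 carbon.

Step 2
Reactants: 3 pent-4-enoyl chloride
Product: 4 N-methoxy-N-methylpent-4-enamide
Conditions: MeNH(OMe)·HCl (1.1 equiv), pyridine (2.2 equiv), CH2Cl2, 0 °C → rt
Reagents that add atoms: N,O-dimethylhydroxylamine hydrochloride, CNOC.Cl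
Why: N-acylation of the hydroxylamine by an acid chloride (Weinreb amide formation); the terminal alkene is a spectator.

Step 3
Reactants: 2 methyl 2-ethyl-3-oxohexanoate; 4 N-methoxy-N-methylpent-4-enamide
Product: 6 methyl 2,4-diethyl-3,5-dioxonon-8-enoate, via dilithium dienolate 5 (not isolated)
Conditions: LiN(i-Pr)2 (2.3 equiv), THF, −78 → 0 °C; then 4 (1.1 equiv), −78 → 0 °C; aq. NH4Cl
Reagents that add atoms: none
Why: β-Keto ester dianion chemistry (Weiler type): the second deprotonation occurs at C4, and this more reactive terminus attacks the amide carbonyl; acyl substitution on an N-methoxy-N-methylamide stops at the ketone. The product is a mixture of C2/C4 diastereomers and enol forms, which is immaterial because both centres become sp2 in step 4.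

Step 4
Reactants: 6 methyl 2,4-diethyl-3,5-dioxonon-8-enoate
Product: 7 6-(but-3-en-1-yl)-3,5-diethyl-4-hydroxy-2H-pyran-2-one
Conditions: DBU (1.5 equiv), toluene, 80 °C; then 1 M HCl
Reagents that add atoms: none
Why: Base-mediated lactonisation of a 3,5-diketo ester: the enolate oxygen of the C5 ketone attacks the ester carbonyl (6-exo-trig acyl substitution), methanol leaves and tautomerisation gives the 4-hydroxy-2-pyranone.

Step 5
Reactants: 7 6-(but-3-en-1-yl)-3,5-diethyl-4-hydroxy-2H-pyran-2-one
Product: 9 6-(but-3-en-1-yl)-3,5-diethyl-2-methoxy-4H-pyran-4-one, via hydroxypyrylium triflate 8 (not isolated)
Conditions: MeOTf (1.2 equiv), CH2Cl2, 0 °C → rt; then aq. NaHCO3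
Reagents that add atoms: methyl trifluoromethanesulfonate, COS(=O)(=O)C(F)(F)F
Why: O-Alkylation of the neutral 4-hydroxy-2-pyranone by a hard methylating agent takes place at the lactone carbonyl oxygen, its most basic site, and gives the aromatic pyrylium 8; loss of the hydroxyl proton on basic work-up leaves the 2-methoxy-4-pyranone. No base is present during alkylation, since the ambident anion would be methylated at the C4 oxygen, and the acid formed stays bound in 8, which protects the terminal alkene.

Step 6
Reactants: 10 6-bromohex-1-ene; 11 (S)-2-methyloxirane [(S)-propylene oxide]
Product: 14 (S)-non-8-en-2-yl acetate, via hex-5-enylmagnesium bromide 12 (not isolated), via bromomagnesium (S)-non-8-en-2-olate 13 (not isolated)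
Conditions: Mg, THF, rt; CuI (10 mol%), −30 °C, then 11, −30 → 0 °C; Ac2O (3 equiv), DMAP (cat.), 0 °C → rt; aq. NH4Cl
Reagents that add atoms: acetic anhydride, CC(=O)OC(C)=O
Why: Copper-catalysed SN2 opening of a terminal epoxide by a Grignard reagent at the unsubstituted carbon, followed by acylation of the magnesium alkoxide in the same flask. The C–O stereocentre of 11 is not a reacting centre, so its S configuration passes unchanged into 13 and 14.

Step 7
Reactants: 9 6-(but-3-en-1-yl)-3,5-diethyl-2-methoxy-4H-pyran-4-one; 14 (S)-non-8-en-2-yl acetate (3 equiv)
Product: 15 (2S,8E)-11-(3,5-diethyl-6-methoxy-4-oxo-4H-pyran-2-yl)undec-8-en-2-yl acetate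
Conditions: RuCl2(H2IMes)(PCy3)(=CHPh) (second-generation Grubbs catalyst, 5 mol%), 1,4-benzoquinone (10 mol%), CH2Cl2, 40 °C, Ar sweep
Reagents that add atoms: none
Why: Olefin cross-metathesis by the Chauvin mechanism: loss of PCy3 gives 14-electron RuCl2(H2IMes)(=CHPh), which adds a terminal alkene in a [2+2] step to a ruthenacyclobutane and cycloreverts to a new alkylidene; a second [2+2]/retro-[2+2] with the other partner joins C3' to C4' and leaves RuCl2(H2IMes)(=CH2), which re-enters the cycle with loss of ethylene. The closest known reaction type is ruthenium-catalysed cross-metathesis of two unhindered monosubstituted alkenes. No ring is closed and no stereocentre is created; the alkene geometry drifts towards E by secondary metathesis and does not matter, since the bond is saturated in step 8. The step needs cross- over self-coupling; because both partners and both self-dimers react reversibly at similar rates, this is secured by mass action, with 14 in threefold excess, ethylene swept out and 9 as the limiting partner. It needs chemoselectivity for the terminal alkenes, which the substrate provides: the ring double bonds of 9 are tetrasubstituted and part of a push–pull system, and neither the acetate nor the ring oxygens can form a stable chelate with the alkylidene. It needs the double bond to stay where it forms, which 1,4-benzoquinone supports by intercepting Ru–H decomposition products that cause migration. The C10' stereocentre lies five methylenes from the reacting carbon and is not touched.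

Step 8
Reactants: 15 (2S,8E)-11-(3,5-diethyl-6-methoxy-4-oxo-4H-pyran-2-yl)undec-8-en-2-yl acetate
Product: 16 (2S)-11-(3,5-diethyl-6-methoxy-4-oxo-4H-pyran-2-yl)undecan-2-yl acetate, that is 6-[(10S)-10-acetoxyundecyl]-3,5-diethyl-2-methoxy-4H-pyran-4-one
Conditions: H2 (1 atm), 10% Pd/C, EtOAc, rt
Reagents that add atoms: none
Why: Heterogeneous catalytic hydrogenation: the unhindered 1,2-disubstituted chain alkene of either geometry is reduced quickly, whereas the tetrasubstituted vinylogous-ester double bonds of the ring, the C4 carbonyl and the non-allylic acetate are inert under these mild conditions. The stereocentre is remote from the alkene and unaffected.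

## Compound list

1 | methyl butanoate | CCCC(=O)OC | starting material
2 | methyl 2-ethyl-3-oxohexanoate (racemic) | CCCC(=O)C(CC)C(=O)OC | intermediate
3 | pent-4-enoyl chloride | C=CCCC(=O)Cl | starting material
4 | N-methoxy-N-methylpent-4-enamide | C=CCCC(=O)N(C)OC | intermediate
5 | dilithium dienolate (C2,C4-dianion) of methyl 2-ethyl-3-oxohexanoate | [Li+].[Li+].CCC=C([O-])C(CC)=C([O-])OC | intermediate (not isolated)
6 | methyl 2,4-diethyl-3,5-dioxonon-8-enoate (diastereomer and tautomer mixture) | C=CCCC(=O)C(CC)C(=O)C(CC)C(=O)OC | intermediate
7 | 6-(but-3-en-1-yl)-3,5-diethyl-4-hydroxy-2H-pyran-2-one | C=CCCc1oc(=O)c(CC)c(O)c1CC | intermediate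
8 | 6-(but-3-en-1-yl)-3,5-diethyl-4-hydroxy-2-methoxypyrylium trifluoromethanesulfonate | CCc1c(OC)[o+]c(CCC=C)c(CC)c1O.[O-]S(=O)(=O)C(F)(F)F | intermediate (not isolated)
9 | 6-(but-3-en-1-yl)-3,5-diethyl-2-methoxy-4H-pyran-4-one | CCc1c(CCC=C)oc(OC)c(CC)c1=O | intermediate
10 | 6-bromohex-1-ene | C=CCCCCBr | starting material
11 | (S)-2-methyloxirane [(S)-propylene oxide] | C[C@H]1CO1 | starting material
12 | hex-5-enylmagnesium bromide | C=CCCCC[Mg]Br | intermediate (not isolated)
13 | bromomagnesium (S)-non-8-en-2-olate | C=CCCCCC[C@H](C)O[Mg]Br | intermediate (not isolated)
14 | (S)-non-8-en-2-yl acetate | C=CCCCCC[C@H](C)OC(C)=O | intermediate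
15 | (2S,8E)-11-(3,5-diethyl-6-methoxy-4-oxo-4H-pyran-2-yl)undec-8-en-2-yl acetate (E isomer drawn; the Z isomer is expected alongside) | CCc1c(CC/C=C/CCCCC[C@H](C)OC(C)=O)oc(OC)c(CC)c1=O | intermediate
16 | 6-[(10S)-10-acetoxyundecyl]-3,5-diethyl-2-methoxy-4H-pyran-4-one | CCc1c(CCCCCCCCC[C@H](C)OC(C)=O)oc(OC)c(CC)c1=O | target

## Step count and least certain steps

Total: 8 steps. Longest linear sequence: 6 steps (steps 1, 3, 4, 5, 7, 8 from 1). Steps 2 and 6 are one-step side branches.

**Step 7 (key step).** Partner selection and positional fidelity are the likely problems. Self-metathesis of each alkene competes with the cross event on statistical terms, and the catalyst may die before the self-dimers have been fed back. Ru–H species formed on decomposition can also move a double bond along the chain before metathesis, which would change the tether length by one methylene in a way that hydrogenation hides. The fallback sets out from 9, rejoins the route at 16 and makes step 8 unnecessary. It is an alkyl–alkyl Suzuki–Miyaura coupling that forms C4'–C5' in place of C3'=C4'. Epoxide 11 would be opened with commercial but-3-enylmagnesium bromide (CuI cat., THF, −30 °C) and the product acetylated in the flask to (S)-hept-6-en-2-yl acetate F1. Radical anti-Markovnikov addition of HBr (AIBN, hexane, 0 °C) would give (S)-7-bromoheptan-2-yl acetate F2. Hydroboration of 9 with 9-BBN (THF, 0 °C → rt) would give 6-[4-(9-borabicyclo[3.3.1]nonan-9-yl)butyl]-3,5-diethyl-2-methoxy-4H-pyran-4-one F3. This would be coupled without isolation with F2 under Pd(OAc)2/PCy3, K3PO4·H2O, THF, rt, to give 16.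

**Step 3.** Proton transfer may win over C-acylation. The γ-carbanion terminus of 5 is hindered by its ethyl substituent and strongly basic, so it may deprotonate the α-CH2 of 4 and return 2. The fallback sets out from 2 (through 5) and comes back at 6. Aldol addition of 5 to pent-4-enal at −78 °C, which outruns enolisation for an aldehyde, would give methyl 2,4-diethyl-5-hydroxy-3-oxonon-8-enoate F4 as a diastereomer mixture. Oxidation with Dess–Martin periodinane (NaHCO3, CH2Cl2, rt) would then give 6.

**Step 5.** Methylation on the wrong oxygen is the main risk. Any adventitious base would generate the ambident pyranonate, which is methylated at the C4 oxygen and leads into the isomeric 4-methoxy-2-pyranone series. Build-up of free TfOH could also add across the terminal alkene. The fallback sets out from 6 and comes back at 9, bypassing 7 and 8. It is a dehydrative cyclisation of the 3,5-diketo ester with PPh3/CCl4 in THF at rt: Appel-type activation of the enolised C5 oxygen, attack of the ester carbonyl oxygen at C5, then loss of the C2 proton. This is a known way to 2-methoxy-4-pyranones in which the ester methoxy group is kept and no methylation is needed. No new compound arises (entry F0).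

**Step 8.** Loss of chemoselectivity or stalling may occur. Prolonged exposure could begin to saturate a ring double bond, and ruthenium residues carried over from step 7 could poison Pd/C. The fallback goes from 15 to 16 by diimide reduction, with diimide generated from 2-nitrobenzenesulfonyl hydrazide and Et3N in CH2Cl2 at rt. Its concerted syn transfer of H2 is confined to unpolarised, unhindered C=C bonds and leaves the ring alkenes, the carbonyl and the acetate alone. No new compound arises (entry F0).

## Further compounds

F1 | step 7 | (S)-hept-6-en-2-yl acetate | C=CCCC[C@H](C)OC(C)=O
F2 | step 7 | (S)-7-bromoheptan-2-yl acetate | BrCCCCC[C@H](C)OC(C)=O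
F3 | step 7 | 6-[4-(9-borabicyclo[3.3.1]nonan-9-yl)butyl]-3,5-diethyl-2-methoxy-4H-pyran-4-one | CCc1c(CCCCB2C3CCCC2CCC3)oc(OC)c(CC)c1=O
F4 | step 3 | methyl 2,4-diethyl-5-hydroxy-3-oxonon-8-enoate (diastereomer mixture) | C=CCCC(O)C(CC)C(=O)C(CC)C(=O)OC
F0 | step 5 | none | none
F0 | step 8 | none | none
A1 | alternative 1 | methyl (15S)-15-(tert-butyldimethylsilyloxy)-2-ethyl-3-oxohexadec-4-ynoate | CCC(C(=O)OC)C(=O)C#CCCCCCCCCC[C@H](C)O[Si](C)(C)C(C)(C)C
A2 | alternative 1 | 3-ethyl-5-iodo-2-methoxy-6-[(10S)-10-(tert-butyldimethylsilyloxy)undecyl]-4H-pyran-4-one | CCc1c(OC)oc(CCCCCCCCC[C@H](C)O[Si](C)(C)C(C)(C)C)c(I)c1=O
A3 | alternative 2 | 3,5-diethyl-2,6-dimethoxy-4H-pyran-4-one | CCc1c(OC)oc(OC)c(CC)c1=O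
A4 | alternative 2 | [(10S)-10-(tert-butyldimethylsilyloxy)undecyl]magnesium bromide | Br[Mg]CCCCCCCCC[C@H](C)O[Si](C)(C)C(C)(C)C
A5 | alternative 2 | 6-[(10S)-10-(tert-butyldimethylsilyloxy)undecyl]-3,5-diethyl-2-methoxy-4H-pyran-4-one | CCc1c(CCCCCCCCC[C@H](C)O[Si](C)(C)C(C)(C)C)oc(OC)c(CC)c1=O
A6 | alternative 3 | 3,5-diethyl-2-methoxy-6-(10-oxoundecyl)-4H-pyran-4-one | CCc1c(CCCCCCCCCC(C)=O)oc(OC)c(CC)c1=O
A7 | alternative 3 | 3,5-diethyl-6-[(10S)-10-hydroxyundecyl]-2-methoxy-4H-pyran-4-one | CCc1c(CCCCCCCCC[C@H](C)O)oc(OC)c(CC)c1=O
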